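**Retrosynthetic overview**

1. The target is read as catechin-(4α→8)-catechin-(4α→8)-catechin-(4α→8)-catechin (all units 2R,3S). Units 1, 2 and 4 (numbered from the chain top) come from (+)-catechin; unit 3 is built on C8 of unit 4.
2. Last disconnections: the C4(unit 1)–C8(unit 2) and C4(unit 2)–C8(unit 3) bonds, by two Friedel–Crafts chain extensions with a 3-O-acetyl-4-alkoxycatechin (3,4-trans through acetate participation).
3. Unit 3: the C3–OH and C2–H come from hydroboration–oxidation of a flav-2-ene anti to its C4 aryl. Ring C of unit 3 is the only ring made (step 10): a chiral-acid-catalysed formal [4+2] of an ortho-quinone methide with an enamide forms C3–C4 first and then closes the ring at O1–C2.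
4. Enabling feature: in unit 3, O1 is a phenolic oxygen of phloroglucinol ring A ortho to C4a, and C4 is a methine flanked by ring A and by C8 of ring A of unit 4. O1=C8a–C4a=C4 is therefore a latent ortho-quinone methide, and C2 carries the para-oxygenated ring B that stabilises the cation attacked by O1.
5. The methide precursor is a benzhydrol made from 8-lithiated benzylated catechin and a phloroglucinaldehyde, so the C4–C8 bond between units 3 and 4 precedes ring C.

Key step: step 10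

Remark: α is the flavan face that carries the C2 aryl group. The C4 alkoxy epimer of 19 and 20 and the carbinol epimers of 9 and 10 do not matter, because these centres become planar cations. Compound 11 is taken as commercial.

**Route**

Step 1
Reactants: 1 (+)-catechin
Product: 2 5,7,3',4'-tetra-O-benzyl-(+)-catechin
Conditions: BnBr (4.4 equiv), K2CO3, DMF, 0 °C to rt
Reagents that add atoms: benzyl bromide, BrCc1ccccc1
Why: Williamson etherification in which carbonate deprotonates only the four phenols, so the secondary 3-OH stays free and no stereocentre is touched.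

Step 2
Reactants: 2 5,7,3',4'-tetra-O-benzyl-(+)-catechin
Product: 3 3,5,7,3',4'-penta-O-benzyl-(+)-catechin
Conditions: NaH, BnBr, Bu4NI (cat.), DMF, 0 °C to rt
Reagents that add atoms: benzyl bromide, BrCc1ccccc1
Why: Williamson etherification of the secondary alcohol as its sodium alkoxide; with all phenols capped, no base-induced opening at C2 is possible.

Step 3
Reactants: 3 3,5,7,3',4'-penta-O-benzyl-(+)-catechin
Product: 4 8-bromo-3,5,7,3',4'-penta-O-benzyl-(+)-catechin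
Conditions: NBS (1.0 equiv), CH2Cl2, −78 °C to rt
Reagents that add atoms: N-bromosuccinimide, O=C1CCC(=O)N1Br
Why: Electrophilic aromatic bromination, expected at C8, the most nucleophilic position of ring A in benzylated catechins.

Step 4
Reactants: 5 2,4,6-trihydroxybenzaldehyde
Product: 6 4,6-bis(benzyloxy)-2-hydroxybenzaldehyde
Conditions: BnBr (2.1 equiv), K2CO3, DMF, rt
Reagents that add atoms: benzyl bromide, BrCc1ccccc1
Why: Williamson etherification that should stop at the bis-ether, because the last ortho hydroxyl is hydrogen-bonded to the aldehyde.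

Step 5
Reactants: 6 4,6-bis(benzyloxy)-2-hydroxybenzaldehyde
Product: 7 4,6-bis(benzyloxy)-2-(tert-butyldimethylsilyloxy)benzaldehyde
Conditions: TBSCl, imidazole, DMAP (cat.), DMF, rt to 40 °C
Reagents that add atoms: tert-butyldimethylsilyl chloride, CC(C)(C)[Si](C)(C)Cl
Why: Silylation masks the acidic phenol (the future O1) for the organolithium step and can be removed without acid.

Step 6
Reactants: 4 8-bromo-3,5,7,3',4'-penta-O-benzyl-(+)-catechin; 7 4,6-bis(benzyloxy)-2-(tert-butyldimethylsilyloxy)benzaldehyde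
Product: 9 [4,6-bis(benzyloxy)-2-(tert-butyldimethylsilyloxy)phenyl](3,5,7,3',4'-penta-O-benzylcatechin-8-yl)methanol (both carbinol epimers), via 8-lithio-penta-O-benzylcatechin 8 (not isolated)
Conditions: n-BuLi (1.05 equiv), THF, −78 °C; then 7, −78 °C; then AcOH (1.1 equiv), −78 °C
Reagents that add atoms: none
Why: Bromine–lithium exchange gives the C8 aryllithium, which adds 1,2 to the aldehyde and forms the C4(unit 3)–C8(unit 4) bond; the carbinol centre is uncontrolled and is planarised in step 10.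

Step 7
Reactants: 9 silyl-protected benzhydrol
Product: 10 [4,6-bis(benzyloxy)-2-hydroxyphenyl](3,5,7,3',4'-penta-O-benzylcatechin-8-yl)methanol (both carbinol epimers)
Conditions: TBAF (1.1 equiv), AcOH (1.1 equiv), THF, 0 °C; used without chromatography
Reagents that add atoms: none
Why: Fluoride cleaves the aryl silyl ether, and the acetic acid buffer should keep the doubly activated benzhydrol from ionising.

Step 8
Reactants: 11 3',4'-bis(benzyloxy)acetophenone
Product: 12 (E)-3',4'-bis(benzyloxy)acetophenone oxime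
Conditions: NH2OH·HCl, NaOAc, EtOH/H2O, 70 °C
Reagents that add atoms: hydroxylamine hydrochloride, Cl.NO
Why: Oxime condensation of an aryl methyl ketone.

Step 9
Reactants: 12 (E)-3',4'-bis(benzyloxy)acetophenone oxime
Product: 13 N-{1-[3,4-bis(benzyloxy)phenyl]vinyl}acetamide
Conditions: Fe powder, Ac2O, AcOH, toluene, 70 °C
Reagents that add atoms: acetic anhydride, CC(=O)OC(C)=O
Why: Reductive acylation of a ketoxime: iron cleaves the N–O bond of the O-acetyl oxime, and the imine anion is N-acetylated and tautomerises to the secondary enamide.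

Step 10
Reactants: 10 ortho-hydroxybenzhydrol; 13 N-{1-[3,4-bis(benzyloxy)phenyl]vinyl}acetamide
Product: 16 5,7,3',4'-tetra-O-benzylflav-2-ene-(4α→8)-3,5,7,3',4'-penta-O-benzylcatechin, via ortho-quinone methide 14 (not isolated), via 2-acetamidoflavan aminal 15 (not isolated)
Conditions: (R)-TRIP (chiral BINOL hydrogen phosphate, 10 mol %), 13 (1.5 equiv), 4 Å MS, CH2Cl2, 0 °C to rt; then PPTS (10 mol %), 40 °C
Reagents that add atoms: none
Why: The chiral phosphoric acid dehydrates 10 to the ortho-quinone methide 14 (O1=C8a–C4a=C4 of unit 3) and binds it together with the N–H of 13, so that the nucleophilic CH2 terminus of the enamide (future C3) adds to C4 on one face; the closest known reaction type is the chiral-phosphoric-acid-catalysed addition of enamides and 1,3-dicarbonyls to in-situ ortho-quinone methides that leads to 4-aryl-4H-chromenes. The N-acyliminium carbon C2, which carries ring B, is then captured by the phenolic O1 in a 6-exo-trig closure that forms the O1–C2 bond and ring C of unit 3 (aminal 15), and mild acid expels acetamide to leave the C2=C3 enol ether of 16. The only stereocentre that survives is C4, set α by the catalyst, whose 3,3'-aryl groups shield one face of the planar methide (the antipodal acid is taken if the pairing with the catechin unit proves mismatched); C2 of 15 is transient. Regioselectivity is secured because only the CH2 carbon of 13 is nucleophilic and O1 is the only free hydroxyl (the 3-OH of unit 4 is benzylated), and chemoselectivity because the enamide is a far better nucleophile than the free ring-A positions. One operation thus brings in C2, C3 and ring B, makes the C3–C4 and O1–C2 bonds and sets the centre that dictates C3 and C2 in step 11.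

Step 11
Reactants: 16 flav-2-ene-(4α→8)-catechin nonabenzyl ether
Product: 18 5,7,3',4'-tetra-O-benzylcatechin-(4α→8)-3,5,7,3',4'-penta-O-benzylcatechin (upper 3-OH free), via C3 alkylborane 17 (not isolated)
Conditions: BH3·THF (3 equiv), THF, 0 °C to rt; then NaOH (aq), H2O2, 0 °C
Reagents that add atoms: hydrogen peroxide, OO
Why: Brown hydroboration–oxidation: borane adds syn with boron at C3 (β to O1 and to ring B) from the β face, anti to the pseudo-axial C4 aryl, so after oxidation with retention the 3-OH and the C2–H are β and ring B is α, which is the 2,3-trans-3,4-trans array.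

Step 12
Reactants: 2 5,7,3',4'-tetra-O-benzyl-(+)-catechin
Product: 19 4β-(2-ethoxyethoxy)-5,7,3',4'-tetra-O-benzylcatechin
Conditions: DDQ (1.5 equiv), 2-ethoxyethanol (excess), CH2Cl2, rt
Reagents that add atoms: 2-ethoxyethanol, CCOCCO
Why: Benzylic oxidation by hydride abstraction at C4 gives the ring-A-stabilised cation, which the alcohol traps (expected cis to the 3-OH).

Step 13
Reactants: 19 4β-(2-ethoxyethoxy)-5,7,3',4'-tetra-O-benzylcatechin
Product: 20 3-O-acetyl-4β-(2-ethoxyethoxy)-5,7,3',4'-tetra-O-benzylcatechin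
Conditions: Ac2O, pyridine, DMAP (cat.), rt
Reagents that add atoms: acetic anhydride, CC(=O)OC(C)=O
Why: Acylation installs the 3-acetate that will participate at C4.

Step 14
Reactants: 18 dimer nucleophile; 20 3-O-acetyl-4-alkoxy electrophile
Product: 21 3-O-acetyl-tetra-O-benzylcatechin-(4α→8)-tetra-O-benzylcatechin-(4α→8)-penta-O-benzylcatechin
Conditions: TMSOTf (0.2 equiv), CH2Cl2, −78 °C; 18 in excess (2–3 equiv), surplus recovered
Reagents that add atoms: none
Why: Friedel–Crafts alkylation: TMSOTf ionises the C4 ether, the 3-acetate bridges the β face of the cation, and C8 of the upper unit of 18 attacks from the α face to give the 3,4-trans (4α→8) bond, while excess 18 suppresses self-condensation of 20.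

Step 15
Reactants: 21 trimer nucleophile; 20 3-O-acetyl-4-alkoxy electrophile
Product: 22 protected tetramer (3-O-acetyl on units 1 and 2, free 3-OH on unit 3, 3-O-benzyl on unit 4, seventeen benzyl ethers)
Conditions: TMSOTf (0.2 equiv), CH2Cl2, −78 °C; 21 in excess, surplus recovered
Reagents that add atoms: none
Why: Same acetate-directed Friedel–Crafts chain extension, now at C8 of the top unit of 21, again giving the 4α→8 (3,4-trans) bond.

Step 16
Reactants: 22 protected tetramer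
Product: 23 heptadeca-O-benzyl tetramer (3-OH free on units 1–3)
Conditions: NaOMe (cat.), MeOH/THF, 40 °C
Reagents that add atoms: none
Why: Zemplén transesterification removes both acetates; no free phenol is present, so the flavan units are not exposed to base-induced epimerisation.

Step 17
Reactants: 23 heptadeca-O-benzyl tetramer
Product: 24 catechin-(4α→8)-catechin-(4α→8)-catechin-(4α→8)-catechin (target)
Conditions: H2 (1 atm), Pd(OH)2/C, THF/MeOH/H2O, rt
Reagents that add atoms: none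
Why: Hydrogenolysis cleaves the sixteen aryl benzyl ethers and the one alkyl benzyl ether under neutral conditions that leave the interflavan bonds intact.

**Compound list**

1 | (+)-catechin, (2R,3S) | Oc1cc(O)c2c(c1)O[C@H](c1ccc(O)c(O)c1)[C@@H](O)C2 | starting material
2 | 5,7,3',4'-tetra-O-benzyl-(+)-catechin | c1c(OCc3ccccc3)cc(OCc3ccccc3)c2c1O[C@H](c1ccc(OCc3ccccc3)c(OCc3ccccc3)c1)[C@@H](O)C2 | intermediate
3 | 3,5,7,3',4'-penta-O-benzyl-(+)-catechin | c1c(OCc3ccccc3)cc(OCc3ccccc3)c2c1O[C@H](c1ccc(OCc3ccccc3)c(OCc3ccccc3)c1)[C@@H](OCc3ccccc3)C2 | intermediate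
4 | 8-bromo-3,5,7,3',4'-penta-O-benzyl-(+)-catechin | Brc1c(OCc3ccccc3)cc(OCc3ccccc3)c2c1O[C@H](c1ccc(OCc3ccccc3)c(OCc3ccccc3)c1)[C@@H](OCc3ccccc3)C2 | intermediate
5 | 2,4,6-trihydroxybenzaldehyde | O=Cc1c(O)cc(O)cc1O | starting material
6 | 4,6-bis(benzyloxy)-2-hydroxybenzaldehyde | O=Cc1c(O)cc(OCc2ccccc2)cc1OCc1ccccc1 | intermediate
7 | 4,6-bis(benzyloxy)-2-(tert-butyldimethylsilyloxy)benzaldehyde | O=Cc1c(O[Si](C)(C)C(C)(C)C)cc(OCc2ccccc2)cc1OCc1ccccc1 | intermediate
8 | 8-lithio-3,5,7,3',4'-penta-O-benzylcatechin | [Li]c1c(OCc3ccccc3)cc(OCc3ccccc3)c2c1O[C@H](c1ccc(OCc3ccccc3)c(OCc3ccccc3)c1)[C@@H](OCc3ccccc3)C2 | intermediate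
9 | [4,6-bis(benzyloxy)-2-(tert-butyldimethylsilyloxy)phenyl](penta-O-benzylcatechin-8-yl)methanol, both carbinol epimers | CC(C)(C)[Si](C)(C)Oc1cc(OCc2ccccc2)cc(OCc2ccccc2)c1C(O)c1c(OCc3ccccc3)cc(OCc3ccccc3)c2c1O[C@H](c1ccc(OCc3ccccc3)c(OCc3ccccc3)c1)[C@@H](OCc3ccccc3)C2 | intermediate
10 | [4,6-bis(benzyloxy)-2-hydroxyphenyl](penta-O-benzylcatechin-8-yl)methanol, both carbinol epimers | Oc1cc(OCc2ccccc2)cc(OCc2ccccc2)c1C(O)c1c(OCc3ccccc3)cc(OCc3ccccc3)c2c1O[C@H](c1ccc(OCc3ccccc3)c(OCc3ccccc3)c1)[C@@H](OCc3ccccc3)C2 | intermediate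
11 | 3',4'-bis(benzyloxy)acetophenone | CC(=O)c1ccc(OCc2ccccc2)c(OCc2ccccc2)c1 | starting material
12 | (E)-3',4'-bis(benzyloxy)acetophenone oxime | C/C(=N\O)c1ccc(OCc2ccccc2)c(OCc2ccccc2)c1 | intermediate
13 | N-{1-[3,4-bis(benzyloxy)phenyl]vinyl}acetamide | C=C(NC(C)=O)c1ccc(OCc2ccccc2)c(OCc2ccccc2)c1 | intermediate
14 | ortho-quinone methide: 3,5-bis(benzyloxy)-6-[(penta-O-benzylcatechin-8-yl)methylene]cyclohexa-2,4-dien-1-one | O=C1C=C(OCc2ccccc2)C=C(OCc2ccccc2)C1=Cc1c(OCc3ccccc3)cc(OCc3ccccc3)c2c1O[C@H](c1ccc(OCc3ccccc3)c(OCc3ccccc3)c1)[C@@H](OCc3ccccc3)C2 | intermediate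
15 | 2-acetamido-5,7,3',4'-tetra-O-benzylflavan-(4α→8)-penta-O-benzylcatechin (N,O-aminal, C2 epimers) | c1c(OCc3ccccc3)cc(OCc3ccccc3)c2c1OC(NC(C)=O)(c1ccc(OCc3ccccc3)c(OCc3ccccc3)c1)C[C@@H]2c1c(OCc3ccccc3)cc(OCc3ccccc3)c2c1O[C@H](c1ccc(OCc3ccccc3)c(OCc3ccccc3)c1)[C@@H](OCc3ccccc3)C2 | intermediate
16 | 5,7,3',4'-tetra-O-benzylflav-2-ene-(4α→8)-3,5,7,3',4'-penta-O-benzylcatechin (C4: H β, aryl α) | c1c(OCc3ccccc3)cc(OCc3ccccc3)c2c1OC(c1ccc(OCc3ccccc3)c(OCc3ccccc3)c1)=C[C@@H]2c1c(OCc3ccccc3)cc(OCc3ccccc3)c2c1O[C@H](c1ccc(OCc3ccccc3)c(OCc3ccccc3)c1)[C@@H](OCc3ccccc3)C2 | intermediate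
17 | C3 alkylborane of 16 (2α-aryl, 3β-boryl, 4α-aryl) | c1c(OCc3ccccc3)cc(OCc3ccccc3)c2c1O[C@H](c1ccc(OCc3ccccc3)c(OCc3ccccc3)c1)[C@@H](B)[C@@H]2c1c(OCc3ccccc3)cc(OCc3ccccc3)c2c1O[C@H](c1ccc(OCc3ccccc3)c(OCc3ccccc3)c1)[C@@H](OCc3ccccc3)C2 | intermediate
18 | 5,7,3',4'-tetra-O-benzylcatechin-(4α→8)-3,5,7,3',4'-penta-O-benzylcatechin | c1c(OCc3ccccc3)cc(OCc3ccccc3)c2c1O[C@H](c1ccc(OCc3ccccc3)c(OCc3ccccc3)c1)[C@@H](O)[C@@H]2c1c(OCc3ccccc3)cc(OCc3ccccc3)c2c1O[C@H](c1ccc(OCc3ccccc3)c(OCc3ccccc3)c1)[C@@H](OCc3ccccc3)C2 | intermediate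
19 | 4β-(2-ethoxyethoxy)-5,7,3',4'-tetra-O-benzylcatechin (2R,3S,4S) | c1c(OCc3ccccc3)cc(OCc3ccccc3)c2c1O[C@H](c1ccc(OCc3ccccc3)c(OCc3ccccc3)c1)[C@@H](O)[C@H]2OCCOCC | intermediate
20 | 3-O-acetyl-4β-(2-ethoxyethoxy)-5,7,3',4'-tetra-O-benzylcatechin | c1c(OCc3ccccc3)cc(OCc3ccccc3)c2c1O[C@H](c1ccc(OCc3ccccc3)c(OCc3ccccc3)c1)[C@@H](OC(C)=O)[C@H]2OCCOCC | intermediate
21 | 3-O-acetyl-tetra-O-benzylcatechin-(4α→8)-tetra-O-benzylcatechin-(4α→8)-penta-O-benzylcatechin | c1c(OCc3ccccc3)cc(OCc3ccccc3)c2c1O[C@H](c1ccc(OCc3ccccc3)c(OCc3ccccc3)c1)[C@@H](OC(C)=O)[C@@H]2c1c(OCc3ccccc3)cc(OCc3ccccc3)c2c1O[C@H](c1ccc(OCc3ccccc3)c(OCc3ccccc3)c1)[C@@H](O)[C@@H]2c1c(OCc3ccccc3)cc(OCc3ccccc3)c2c1O[C@H](c1ccc(OCc3ccccc3)c(OCc3ccccc3)c1)[C@@H](OCc3ccccc3)C2 | intermediate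
22 | protected tetramer: 3-O-acetyl-tetra-O-benzylcatechin-(4α→8)-3-O-acetyl-tetra-O-benzylcatechin-(4α→8)-tetra-O-benzylcatechin-(4α→8)-penta-O-benzylcatechin | c1c(OCc3ccccc3)cc(OCc3ccccc3)c2c1O[C@H](c1ccc(OCc3ccccc3)c(OCc3ccccc3)c1)[C@@H](OC(C)=O)[C@@H]2c1c(OCc3ccccc3)cc(OCc3ccccc3)c2c1O[C@H](c1ccc(OCc3ccccc3)c(OCc3ccccc3)c1)[C@@H](OC(C)=O)[C@@H]2c1c(OCc3ccccc3)cc(OCc3ccccc3)c2c1O[C@H](c1ccc(OCc3ccccc3)c(OCc3ccccc3)c1)[C@@H](O)[C@@H]2c1c(OCc3ccccc3)cc(OCc3ccccc3)c2c1O[C@H](c1ccc(OCc3ccccc3)c(OCc3ccccc3)c1)[C@@H](OCc3ccccc3)C2 | intermediate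
23 | heptadeca-O-benzyl tetramer, 3-OH free on units 1–3 | c1c(OCc3ccccc3)cc(OCc3ccccc3)c2c1O[C@H](c1ccc(OCc3ccccc3)c(OCc3ccccc3)c1)[C@@H](O)[C@@H]2c1c(OCc3ccccc3)cc(OCc3ccccc3)c2c1O[C@H](c1ccc(OCc3ccccc3)c(OCc3ccccc3)c1)[C@@H](O)[C@@H]2c1c(OCc3ccccc3)cc(OCc3ccccc3)c2c1O[C@H](c1ccc(OCc3ccccc3)c(OCc3ccccc3)c1)[C@@H](O)[C@@H]2c1c(OCc3ccccc3)cc(OCc3ccccc3)c2c1O[C@H](c1ccc(OCc3ccccc3)c(OCc3ccccc3)c1)[C@@H](OCc3ccccc3)C2 | intermediate
24 | catechin-(4α→8)-catechin-(4α→8)-catechin-(4α→8)-catechin | Oc1cc(O)c2c(c1)O[C@H](c1ccc(O)c(O)c1)[C@@H](O)[C@@H]2c1c(O)cc(O)c2c1O[C@H](c1ccc(O)c(O)c1)[C@@H](O)[C@@H]2c1c(O)cc(O)c2c1O[C@H](c1ccc(O)c(O)c1)[C@@H](O)[C@@H]2c1c(O)cc(O)c2c1O[C@H](c1ccc(O)c(O)c1)[C@@H](O)C2 | target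

**Step count and risks**

Total step count: 17. Longest linear sequence: 11 steps (1, 2, 3, 6, 7, 10, 11, 14, 15, 16, 17).

Steps most likely to fail:

Step 10. The facial control by the catalyst may be eroded at the hindered, strongly stabilised methide (mismatch with the resident catechin unit). Carbon–carbon bond formation may be slow. During the expulsion of acetamide the 4-aryl group may be lost by retro-Friedel–Crafts ionisation to a flavylium ion. The fallback sets out from 6 and 11 and comes back at 18. Claisen–Schmidt condensation of 6 with 11 (KOH, EtOH, rt) gives (E)-1-[3,4-bis(benzyloxy)phenyl]-3-[4,6-bis(benzyloxy)-2-hydroxyphenyl]prop-2-en-1-one F1. Luche reduction (NaBH4, CeCl3·7H2O, MeOH/THF, 0 °C) gives the allylic alcohol F2. A chiral BINOL-derived N-triflylphosphoramide (toluene, −78 °C) ionises F2 to the allyl cation, and its chiral counter-anion directs the phenol onto C2, closing ring C at O1–C2 to give (2S)-5,7,3',4'-tetrakis(benzyloxy)flav-3-ene F3. Dimethyldioxirane (acetone/CH2Cl2, −40 °C) epoxidises the face anti to the C2 aryl to give the 3β,4β-epoxide F4. This is opened in the same flask at C4 by C8 of 3 (BF3·OEt2 cat., −78 °C, anti attack) to give 18.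

Step 11. The C3 borane may open ring C by β-alkoxy elimination, or borane may add with incomplete facial selectivity. The fallback sets out from 16 and comes back at 18. Dimethyldioxirane (acetone/CH2Cl2, −78 °C) epoxidises the enol ether anti to the C4 aryl to give the 2β,3β-epoxide F5. DIBAL-H (toluene, −78 °C) then coordinates the epoxide oxygen, opens the C2–O bond to the cation stabilised by O1 and ring B, and delivers hydride to the same (β) face, giving 18.

Step 15. The electrophile may self-condense, and the chain may be extended further or attacked at C6, when the valuable trimer cannot be used in large excess. The fallback sets out from 20 and comes back at 24. NBS (CH2Cl2, −78 °C) gives the 8-bromo electrophile F6, whose ring A is blocked and deactivated. TMSOTf-promoted coupling with an equimolar amount of 21 gives the 8-bromo tetramer F7, which cannot be extended further. NaOMe in MeOH/THF gives the triol F8. Hydrogenolysis (H2, Pd(OH)2/C, Et3N, THF/MeOH/H2O) removes the benzyl groups together with the bromine to give 24.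

**Further compounds**

F1 | step 10 | (E)-1-[3,4-bis(benzyloxy)phenyl]-3-[4,6-bis(benzyloxy)-2-hydroxyphenyl]prop-2-en-1-one | O=C(/C=C/c1c(O)cc(OCc2ccccc2)cc1OCc1ccccc1)c1ccc(OCc2ccccc2)c(OCc2ccccc2)c1
F2 | step 10 | (E)-1-[3,4-bis(benzyloxy)phenyl]-3-[4,6-bis(benzyloxy)-2-hydroxyphenyl]prop-2-en-1-ol (racemic) | OC(/C=C/c1c(O)cc(OCc2ccccc2)cc1OCc1ccccc1)c1ccc(OCc2ccccc2)c(OCc2ccccc2)c1
F3 | step 10 | (2S)-5,7,3',4'-tetrakis(benzyloxy)flav-3-ene (2-aryl α) | c1c(OCc3ccccc3)cc(OCc3ccccc3)c2c1O[C@H](c1ccc(OCc3ccccc3)c(OCc3ccccc3)c1)C=C2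
F4 | step 10 | 3β,4β-epoxy-5,7,3',4'-tetrakis(benzyloxy)flavan (2-aryl α) | c1c(OCc3ccccc3)cc(OCc3ccccc3)c2c1O[C@H](c1ccc(OCc3ccccc3)c(OCc3ccccc3)c1)[C@@H]4[C@H]2O4
F5 | step 11 | 2β,3β-epoxy-5,7,3',4'-tetra-O-benzylflavan-(4α→8)-penta-O-benzylcatechin | c1c(OCc3ccccc3)cc(OCc3ccccc3)c2c1O[C@]4(c1ccc(OCc3ccccc3)c(OCc3ccccc3)c1)[C@@H](O4)[C@@H]2c1c(OCc3ccccc3)cc(OCc3ccccc3)c2c1O[C@H](c1ccc(OCc3ccccc3)c(OCc3ccccc3)c1)[C@@H](OCc3ccccc3)C2
F6 | step 15 | 3-O-acetyl-8-bromo-4β-(2-ethoxyethoxy)-5,7,3',4'-tetra-O-benzylcatechin | Brc1c(OCc3ccccc3)cc(OCc3ccccc3)c2c1O[C@H](c1ccc(OCc3ccccc3)c(OCc3ccccc3)c1)[C@@H](OC(C)=O)[C@H]2OCCOCC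
F7 | step 15 | 8-bromo derivative (unit 1) of protected tetramer 22 | Brc1c(OCc3ccccc3)cc(OCc3ccccc3)c2c1O[C@H](c1ccc(OCc3ccccc3)c(OCc3ccccc3)c1)[C@@H](OC(C)=O)[C@@H]2c1c(OCc3ccccc3)cc(OCc3ccccc3)c2c1O[C@H](c1ccc(OCc3ccccc3)c(OCc3ccccc3)c1)[C@@H](OC(C)=O)[C@@H]2c1c(OCc3ccccc3)cc(OCc3ccccc3)c2c1O[C@H](c1ccc(OCc3ccccc3)c(OCc3ccccc3)c1)[C@@H](O)[C@@H]2c1c(OCc3ccccc3)cc(OCc3ccccc3)c2c1O[C@H](c1ccc(OCc3ccccc3)c(OCc3ccccc3)c1)[C@@H](OCc3ccccc3)C2
F8 | step 15 | 8-bromo derivative (unit 1) of heptadeca-O-benzyl tetramer 23 | Brc1c(OCc3ccccc3)cc(OCc3ccccc3)c2c1O[C@H](c1ccc(OCc3ccccc3)c(OCc3ccccc3)c1)[C@@H](O)[C@@H]2c1c(OCc3ccccc3)cc(OCc3ccccc3)c2c1O[C@H](c1ccc(OCc3ccccc3)c(OCc3ccccc3)c1)[C@@H](O)[C@@H]2c1c(OCc3ccccc3)cc(OCc3ccccc3)c2c1O[C@H](c1ccc(OCc3ccccc3)c(OCc3ccccc3)c1)[C@@H](O)[C@@H]2c1c(OCc3ccccc3)cc(OCc3ccccc3)c2c1O[C@H](c1ccc(OCc3ccccc3)c(OCc3ccccc3)c1)[C@@H](OCc3ccccc3)C2
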